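## Retrosynthetic overview

1. Target 10 is fisetinidol-(4α→2')-robinetin, (2R,3S,4S), 2,3-trans-3,4-trans. The last bond made is C4–C2', by trapping the flavan-4-yl cation (quinone methide 9) from (+)-mollisacacidin 7 with bought robinetin 8; C2/C3 control C4.
2. 7 comes from (+)-fustin 6 by C4=O reduction, and 6 from its tri-O-benzyl ether 5 by hydrogenolysis.
3. Key disconnection: the O1–C2 and C3–O bonds of flavan ring C. 5 is made from 2'-hydroxychalcone 3 by a one-pot asymmetric epoxidation / 6-endo phenol epoxide opening, which closes the ring and sets C2 and C3.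
4. 3 comes from a Claisen–Schmidt condensation of 1 and 2.
5. Ring order: rings A and B of the flavan half and all rings of 8 are bought; flavan ring C is the only ring formed (step 2).

Assumption: robinetin 8 is bought as a catalogue flavonol in gram lots (used in excess and recovered); 1 and 2 are bulk benzyl-protected building blocks.

## Route

Step 1
Reactants: 1 1-[4-(benzyloxy)-2-hydroxyphenyl]ethan-1-one; 2 3,4-bis(benzyloxy)benzaldehyde
Product: 3 (E)-tri-O-benzylbutein
Conditions: KOH (50% aq., 5 equiv, base only), EtOH, rt, 36 h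
Reagents that add atoms: none
Why: Claisen–Schmidt aldol condensation; the conjugated, hydrogen-bonded 2'-hydroxychalcone forms as the E isomer and crystallises.

Step 2
Reactants: 3 (E)-tri-O-benzylbutein
Product: 5 7,3',4'-tri-O-benzyl-(2R,3R)-fustin, via epoxy ketone 4 (not isolated)
Conditions: Sc(OTf)3 (5 mol%), 1,1'-(propane-1,3-diyl)bis[N-(2,6-diisopropylphenyl)pyrrolidine-2-carboxamide] 1,1'-dioxide (6 mol%; the proline antipode that gives the αR,βS epoxide), 35% aq. H2O2 (1.5 equiv), THF, 0 °C, 12 h; then CSA (10 mol%), 35 °C, 2 h, one pot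
Reagents that add atoms: hydrogen peroxide, OO
Why: Proposed new method: a one-pot asymmetric oxidative ring closure of a 2'-hydroxychalcone with the ortho-phenol left free — the chiral trivalent-scandium N,N'-dioxide complex binds the carbonyl of 3 (second contact through the neighbouring phenol OH), delivers scandium-bound hydroperoxide to one face of Cβ, and the enolate closes to the (αR,βS)-epoxide 4 (Weitz–Scheffer; this fixes the future C3–O bond as R); the phenol then opens the acid-activated epoxide at the para-benzyloxy-stabilised benzylic Cβ in a 6-endo sense with inversion, giving the 2,3-trans ring with C2 = R (if the opening is SN1-like, closure to the diequatorial trans isomer is still favoured, so C3 controls C2); the closest known chemistry is the chiral N,N'-dioxide–Sc(OTf)3/H2O2 epoxidation of simple chalcones and the stepwise Algar–Flynn–Oyamada-type cyclisation of 2'-O-deprotected chalcone epoxides, neither run so far as an enantioselective one-pot process on an unprotected 2'-hydroxychalcone.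

Step 3
Reactants: 5 7,3',4'-tri-O-benzyl-(2R,3R)-fustin
Product: 6 (+)-fustin
Conditions: H2 (1 atm), 10% Pd/C, EtOAc–MeOH (1:1), rt, 3 h
Reagents that add atoms: none
Why: Catalytic hydrogenolysis of the three aryl benzyl ethers under neutral conditions at 1 atm leaves the aryl ketone and the C2/C3 stereocentres untouched.

Step 4
Reactants: 6 (+)-fustin
Product: 7 (+)-mollisacacidin
Conditions: NaBH4 (3 equiv), EtOH, 0 °C to rt, 2 h; work-up at pH 6
Reagents that add atoms: none
Why: Borohydride reduction of the C4 ketone by axial hydride delivery gives mainly the 3,4-trans diol without touching C2/C3; the C4 configuration is erased again in step 5, so its ratio does not matter.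

Step 5
Reactants: 7 (+)-mollisacacidin; 8 robinetin
Product: 10 fisetinidol-(4α→2')-robinetin, via quinone methide 9 (not isolated)
Conditions: 0.1 M aq. HCl–1,4-dioxane (1:1), rt, N2, dark, 24 h, fourfold molar excess of the flavonol (unreacted part recovered); Sephadex LH-20 (EtOH)
Reagents that add atoms: none
Why: Biomimetic flavan-4-yl cation Friedel–Crafts condensation (classical leucofisetinidin coupling): ionisation of the 7-OH-activated benzylic C4–OH with loss of water gives 9 (reacting as its O-protonated cation), which is attacked by C2' (= C6' by symmetry, ortho and para to two OH groups) of the pyrogallol ring of 8 on the face anti to the C3–OH, setting C4 as S (3,4-trans, 4α).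

## Compound list

1 | 1-[4-(benzyloxy)-2-hydroxyphenyl]ethan-1-one | CC(=O)c1ccc(OCc2ccccc2)cc1O | starting material
2 | 3,4-bis(benzyloxy)benzaldehyde | O=Cc1ccc(OCc2ccccc2)c(OCc2ccccc2)c1 | starting material
3 | (E)-1-[4-(benzyloxy)-2-hydroxyphenyl]-3-[3,4-bis(benzyloxy)phenyl]prop-2-en-1-one (tri-O-benzylbutein) | O=C(/C=C/c1ccc(OCc2ccccc2)c(OCc2ccccc2)c1)c1ccc(OCc2ccccc2)cc1O | intermediate
4 | [4-(benzyloxy)-2-hydroxyphenyl]{(2R,3S)-3-[3,4-bis(benzyloxy)phenyl]oxiran-2-yl}methanone (trans-αR,βS epoxy ketone) | O=C([C@@H]1O[C@H]1c1ccc(OCc2ccccc2)c(OCc2ccccc2)c1)c1ccc(OCc2ccccc2)cc1O | intermediate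
5 | (2R,3R)-7-(benzyloxy)-2-[3,4-bis(benzyloxy)phenyl]-3-hydroxychroman-4-one (tri-O-benzylfustin) | O=C1c2ccc(OCc3ccccc3)cc2O[C@H](c2ccc(OCc3ccccc3)c(OCc3ccccc3)c2)[C@H]1O | intermediate
6 | (2R,3R)-2-(3,4-dihydroxyphenyl)-3,7-dihydroxychroman-4-one ((+)-fustin) | O=C1c2ccc(O)cc2O[C@H](c2ccc(O)c(O)c2)[C@H]1O | intermediate
7 | (2R,3S,4R)-2-(3,4-dihydroxyphenyl)chromane-3,4,7-triol ((+)-mollisacacidin, 2,3-trans-3,4-trans) | O[C@@H]1c2ccc(O)cc2O[C@H](c2ccc(O)c(O)c2)[C@H]1O | intermediate
8 | 3,7-dihydroxy-2-(3,4,5-trihydroxyphenyl)-4H-chromen-4-one (robinetin) | O=c1c(O)c(-c2cc(O)c(O)c(O)c2)oc2cc(O)ccc12 | starting material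
9 | (2R,3S)-2-(3,4-dihydroxyphenyl)-3-hydroxy-2,3-dihydro-7H-chromen-7-one (ring A para-quinone methide; its O-protonated form is the flavan-4-yl cation) | O=C1C=CC2=C[C@H](O)[C@@H](c3ccc(O)c(O)c3)OC2=C1 | intermediate
10 | 2-{2-[(2R,3S,4S)-2-(3,4-dihydroxyphenyl)-3,7-dihydroxy-3,4-dihydro-2H-chromen-4-yl]-3,4,5-trihydroxyphenyl}-3,7-dihydroxy-4H-chromen-4-one | O=c1c(O)c(-c2cc(O)c(O)c(O)c2[C@@H]2c3ccc(O)cc3O[C@H](c3ccc(O)c(O)c3)[C@H]2O)oc2cc(O)ccc12 | target

## Step count and risks

Total steps: 5. Longest linear sequence: 5 steps (1 or 2 to 10).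

The three steps most likely to fail are step 2, step 5 and step 3.

**Step 2 (the proposed new step).**
- Risks: scandium-catalysed oxa-Michael closure of 3 to the racemic flavanone before epoxidation; low or reversed enantioselectivity because the chelating ortho-phenol changes the binding mode; aroyl migration of 4 (isoflavone pathway) or 5-exo opening to an aurone-type product.
- The sense of induction is checked at 6 against natural (+)-fustin, and the other ligand antipode is used if it is reversed.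
- Fallback (known chemistry), setting out from 1 and coming back at 5: protect the ortho-phenol of 1 with MOMCl/NaH in DMF to give 1-[4-(benzyloxy)-2-(methoxymethoxy)phenyl]ethan-1-one F1. Condense F1 with 2 (KOH, EtOH) to the 2'-O-MOM chalcone (E)-1-[4-(benzyloxy)-2-(methoxymethoxy)phenyl]-3-[3,4-bis(benzyloxy)phenyl]prop-2-en-1-one F2. Epoxidise F2 under Juliá–Colonna conditions (poly-L-leucine, urea–H2O2, DBU, THF) to [4-(benzyloxy)-2-(methoxymethoxy)phenyl]{(2R,3S)-3-[3,4-bis(benzyloxy)phenyl]oxiran-2-yl}methanone F3. Treat F3 with HCl in MeOH at 50 °C, which removes the MOM group and closes ring C to give 5.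

**Step 5.**
- Risks: C2' of 8 is hindered and deactivated by the chromone, so self-condensation of 7 through its own ring A, or bis-arylation, may win; some 4β isomer is also expected.
- Fallback, setting out from 7 and coming back at 10: use the more nucleophilic, non-conjugated pyrogallol ring of purchased (2R,3R)-dihydrorobinetin F6 under the same acid conditions to obtain (2R,3R)-2-{2-[(2R,3S,4S)-2-(3,4-dihydroxyphenyl)-3,7-dihydroxychroman-4-yl]-3,4,5-trihydroxyphenyl}-3,7-dihydroxychroman-4-one F7. Then dehydrogenate the dihydroflavonol ring of F7 with I2 (1.1 equiv) and KOAc in AcOH at 90 °C (the classical dihydroflavonol-to-flavonol oxidation) to reach 10.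

**Step 3.**
- Risks: over-reduction of the C4 ketone or hydrogenolysis of the benzylic C2–O bond during debenzylation.
- Fallback, setting out from 5 and coming back at 10: keep the benzyl ethers to the end. Reduce 5 with NaBH4 to (2R,3S,4R)-7-(benzyloxy)-2-[3,4-bis(benzyloxy)phenyl]chromane-3,4-diol F4. Condense F4 with 8 (p-TsOH·H2O 20 mol%, 1,4-dioxane, 40 °C) to 2-{2-[(2R,3S,4S)-7-(benzyloxy)-2-[3,4-bis(benzyloxy)phenyl]-3-hydroxychroman-4-yl]-3,4,5-trihydroxyphenyl}-3,7-dihydroxy-4H-chromen-4-one F5. Remove the three benzyl groups from F5 with H2 and Pd(OH)2/C in THF–MeOH to give 10; no ketone is present at that stage.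

Further compounds

F1 | step 2 | 1-[4-(benzyloxy)-2-(methoxymethoxy)phenyl]ethan-1-one | CC(=O)c1ccc(OCc2ccccc2)cc1OCOC
F2 | step 2 | (E)-1-[4-(benzyloxy)-2-(methoxymethoxy)phenyl]-3-[3,4-bis(benzyloxy)phenyl]prop-2-en-1-one | COCOc1cc(OCc2ccccc2)ccc1C(=O)/C=C/c1ccc(OCc2ccccc2)c(OCc2ccccc2)c1
F3 | step 2 | [4-(benzyloxy)-2-(methoxymethoxy)phenyl]{(2R,3S)-3-[3,4-bis(benzyloxy)phenyl]oxiran-2-yl}methanone | COCOc1cc(OCc2ccccc2)ccc1C(=O)[C@@H]1O[C@H]1c1ccc(OCc2ccccc2)c(OCc2ccccc2)c1
F4 | step 3 | (2R,3S,4R)-7-(benzyloxy)-2-[3,4-bis(benzyloxy)phenyl]chromane-3,4-diol | O[C@@H]1c2ccc(OCc3ccccc3)cc2O[C@H](c2ccc(OCc3ccccc3)c(OCc3ccccc3)c2)[C@H]1O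
F5 | step 3 | 2-{2-[(2R,3S,4S)-7-(benzyloxy)-2-[3,4-bis(benzyloxy)phenyl]-3-hydroxychroman-4-yl]-3,4,5-trihydroxyphenyl}-3,7-dihydroxy-4H-chromen-4-one | O=c1c(O)c(-c2cc(O)c(O)c(O)c2[C@@H]2c3ccc(OCc4ccccc4)cc3O[C@H](c3ccc(OCc4ccccc4)c(OCc4ccccc4)c3)[C@H]2O)oc2cc(O)ccc12
F6 | step 5 | (2R,3R)-3,7-dihydroxy-2-(3,4,5-trihydroxyphenyl)chroman-4-one (dihydrorobinetin, purchased) | O=C1c2ccc(O)cc2O[C@H](c2cc(O)c(O)c(O)c2)[C@H]1O
F7 | step 5 | (2R,3R)-2-{2-[(2R,3S,4S)-2-(3,4-dihydroxyphenyl)-3,7-dihydroxychroman-4-yl]-3,4,5-trihydroxyphenyl}-3,7-dihydroxychroman-4-one | O=C1c2ccc(O)cc2O[C@H](c2cc(O)c(O)c(O)c2[C@@H]2c3ccc(O)cc3O[C@H](c3ccc(O)c(O)c3)[C@H]2O)[C@H]1O
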